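**Assumptions.** (i) Labdane numbering is used for the terpenoid carbons: C1–C10 decalin, C11–C12 side chain, C13–C16 succinimide, C17 exocyclic CH2, C20 angular CH3; α is the face opposite the C10 methyl. On this numbering the target is (2R,3R,5R,9S,10R,12S,13R), i.e. 2α,3β-Cl2 (both equatorial), 5α-H, 9α-H, 10β-Me, and the C12/C13 pair is a syn aldol. (ii) The enantiomers of the two chiral catalysts (steps 2 and 13) are chosen from their usual sense of induction with simple substrates; if either is reversed here, the mirror-image catalyst is used.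

## Retrosynthetic overview

1. Succinimide and C12/C13: catalytic syn-aldol of aldehyde 18 with a doubly activated succinyl donor, then ring closure with NH3 (succinimide formed last).
2. Aldehyde 18 comes from one-carbon homologation of the C11 aldehyde 15.
3. Rings A and B are formed together by an intramolecular Diels–Alder reaction of acyclic enal 13 (2-silyloxy vinylallene + E-trisubstituted enal). It sets C5, C9 and C10 and delivers the masked C6 ketone and the C8 exocyclic methylene.
4. The acyclic chain comes from α-chloroaldehyde 3 by vinylogous Mukaiyama aldol (C1–C2 bond), Appel inversion (C2–Cl) and ester → allenyl ketone conversion.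
5. The first stereocentre (C3–Cl) is set by organocatalytic α-chlorination of achiral aldehyde 2; every later stereocentre is relayed from it or set by a catalyst.

## Forward route

**Step 1**
Reactants: 1, methyl 3,3-dimethylpent-4-enoate
Product: 2, methyl 3,3-dimethyl-5-oxopentanoate
Conditions: PdCl2(PhCN)2 (10 mol %), CuCl2·2H2O (10 mol %), AgNO2 (5 mol %), O2 (1 atm), t-BuOH/MeNO2 15:1, rt
Reagents that add atoms: dioxygen, O=O
Why: Nitrite-modified aldehyde-selective (anti-Markovnikov) Wacker oxidation; the quaternary allylic carbon further disfavours attack at the internal carbon, so the terminal aldehyde forms and the ester is untouched.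

**Step 2**
Reactants: 2
Product: 3, methyl (4R)-4-chloro-3,3-dimethyl-5-oxopentanoate
Conditions: (5R)-5-benzyl-2,2,3-trimethylimidazolidin-4-one·TFA (10 mol %), 2,3,4,5,6,6-hexachlorocyclohexa-2,4-dien-1-one (1.2 equiv), acetone, −30 °C; pentane extraction, used crude
Reagents that add atoms: 2,3,4,5,6,6-hexachlorocyclohexa-2,4-dien-1-one, O=C1C(Cl)=C(Cl)C(Cl)=C(Cl)C1(Cl)Cl
Why: Enamine-catalysed enantioselective α-chlorination of an aldehyde; the E-enamine is chlorinated on the face away from the catalyst benzyl group to give the R chloride (labdane C3), and the adjacent quaternary carbon slows enolisation so the product keeps its ee.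

**Step 3**
Reactants: 4, tert-butyl 3-methylbut-2-enoate
Product: 5, tert-butyl{[(1Z)-1-tert-butoxy-3-methylbuta-1,3-dien-1-yl]oxy}dimethylsilane
Conditions: LDA, THF, −78 °C; TBSCl, DMPU, −78 °C → rt
Reagents that add atoms: tert-butyldimethylsilyl chloride, CC(C)(C)[Si](C)(C)Cl
Why: γ-Deprotonation of the senecioate and O-silylation of the extended enolate gives the vinylogous silyl ketene acetal (no stereocentre; acetal geometry is irrelevant).

**Step 4**
Reactants: 3 and 5
Product: 6, 1-tert-butyl 9-methyl (2E,5S,6R)-6-chloro-5-hydroxy-3,7,7-trimethylnon-2-enedioate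
Conditions: BF3·OEt2 (1.5 equiv), CH2Cl2, −78 °C; cold aq. NaHCO3; crude product taken on at once
Reagents that add atoms: none
Why: Vinylogous Mukaiyama aldol (γ-attack, open transition state); Cornforth/polar Felkin–Anh control by the α-chlorine gives the 1,2-anti chlorohydrin (new carbinol S, labdane C2) and the E-enoate, while any Z-isomer lactonises and is removed.

**Step 5**
Reactants: 6
Product: 7, 1-tert-butyl 9-methyl (2E,5R,6R)-5,6-dichloro-3,7,7-trimethylnon-2-enedioate
Conditions: PPh3, NCS, THF, 0 °C → rt (freshly prepared 6, to pre-empt δ-lactonisation onto the methyl ester)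
Reagents that add atoms: N-chlorosuccinimide, O=C1CCC(=O)N1Cl
Why: Appel-type deoxychlorination; chloride displaces the alkoxyphosphonium by SN2 with inversion, turning the anti-chlorohydrin into the syn (labdane 2R,3R) dichloride, and the two esters are poor neighbouring groups while the non-basic medium limits HCl elimination.

**Step 6**
Reactants: 7 and 8, propargyl bromide (used as its Grignard reagent)
Product: 10, tert-butyl (2E,5R,6R)-5,6-dichloro-3,7,7-trimethyl-9-oxododeca-2,10,11-trienoate (via Weinreb amide 9, not isolated)
Conditions: MeNHOMe·HCl (2 equiv) + i-PrMgCl (4 equiv) premixed, THF, −20 → 0 °C; then propargylmagnesium bromide (from 8, Mg, cat. HgCl2, Et2O; 3 equiv), −78 → −40 °C; aq. NH4Cl; then Et3N (0.2 equiv), CH2Cl2, rt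
Reagents that add atoms: none (the three new carbons come from reactant 8; the N(OMe)Me group of 9 is lost again)
Why: One-pot ester → Weinreb amide → ketone acylation; ClMg–N(OMe)Me attacks only the methyl ester (the tert-butyl enoate is inert), the allenyl Grignard adds once to the chelated amide (SE2′) to give the propargyl ketone, and Et3N isomerises it to the conjugated allenyl ketone without touching a stereocentre.

**Step 7**
Reactants: 10
Product: 11, tert-butyl (2E,5R,6R,8Z)-5,6-dichloro-3,7,7-trimethyl-9-[(triethylsilyl)oxy]dodeca-2,8,10,11-tetraenoate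
Conditions: TESCl (3 equiv), THF, −78 °C; LiHMDS (1.15 equiv) added dropwise (internal quench), 15 min; Et3N/pentane work-up
Reagents that add atoms: chlorotriethylsilane, CC[Si](Cl)(CC)CC
Why: Kinetic α′-enolisation and O-silylation; the C5 methylene is the only sp3 α-position, LiHMDS favours the Z(O)-enolate (quaternary substituent cis to oxygen), and in-situ trapping stops the enolate from displacing the γ-chloride to a cyclopropane.

**Step 8**
Reactants: 11
Product: 12, (2E,5R,6R,8Z)-5,6-dichloro-3,7,7-trimethyl-9-[(triethylsilyl)oxy]dodeca-2,8,10,11-tetraen-1-ol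
Conditions: DIBAL-H (2.5 equiv), CH2Cl2, −78 °C; Rochelle salt
Reagents that add atoms: none
Why: Hydride reduction of the enoate to the allylic alcohol; the silyl dienol ether, allene and secondary chlorides are inert and the E-alkene is retained.

**Step 9**
Reactants: 12
Product: 14, labdane-numbered trans-decalin with 2α,3β-Cl2, 4,4-Me2, 5α-H, 6-OTES/Δ6, 8=CH2, 9β-CHO (9α-H), 10β-Me (via enal 13, not isolated)
Conditions: MnO2 (20 equiv), CH2Cl2, rt; filter; PhMe (0.01 M), BHT, 60 °C
Reagents that add atoms: none
Why: Proposed new method: intramolecular Diels–Alder reaction of a 2-silyloxy vinylallene (the α′-silyl enol ether of an allenyl ketone) with a β,β-disubstituted enal generated by allylic oxidation; the electron-rich diene has its largest HOMO coefficient at C5, which bonds to the enal β-carbon C10 (matched "para" polarity), while the sp-hybridised allene carbon C8 closes onto C9 with little steric cost, leaving C8=CH2 exocyclic and C6 as a silyl enol ether; the C1–C4 tether folds as a chair with both chlorines equatorial (the other diene face would put them axial) and is assisted by the gem-dimethyl group, the endo-CHO transition state of the E-enal gives the trans ring fusion, and suprafacial addition places C10-Me and C9-CHO cis, so C5, C9 and C10 are set by C2/C3; closest known reactions are Diels–Alder reactions of siloxy vinylallenes carrying the siloxy group on the allene carbon, vinylallene IMDA reactions and 2-silyloxydiene IMDA/intramolecular double Michael reactions.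

**Step 10**
Reactants: 14
Product: 15, keto aldehyde: as 14 but with 6-oxo and 7-CH2 (8=CH2 retained)
Conditions: TBAF (1.1 equiv)/AcOH (1.5 equiv) premixed, THF, −78 → −40 °C
Reagents that add atoms: none
Why: Fluoride desilylation gives the ammonium dienolate, which AcOH protonates kinetically at the α-carbon C7 (deconjugative protonation) to give the β,γ-unsaturated ketone; buffering protects the C9 aldehyde, and C5 keeps the more stable trans fusion.

**Step 11**
Reactants: 15 and 16, 2-(dichloromethyl)-4,4,5,5-tetramethyl-1,3,2-dioxaborolane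
Product: 18, C12 aldehyde: as 15 but with 9β-CH2CHO (via E-alkenyl boronate 17, not isolated)
Conditions: CrCl2 (8 equiv), LiI (4 equiv), 16 (2 equiv), THF, rt; Florisil filtration; then 30% H2O2, aq. NaHCO3, THF, 0 °C
Reagents that add atoms: hydrogen peroxide, OO (16 supplies the new carbon)
Why: Takai–Utimoto borylolefination (non-basic gem-dichromium reagent, aldehyde-selective over the ketone, so C9 is not enolised) followed by oxidation of the alkenyl boronate to the enol gives the one-carbon-homologated aldehyde with no stereocentre touched.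

**Step 12**
Reactants: 19, succinyl chloride (1 equiv), and 20, 1,3-thiazolidine-2-thione (2.1 equiv; two molecules are incorporated, one at each acyl chloride)
Product: 21, 1,4-bis(2-thioxo-1,3-thiazolidin-3-yl)butane-1,4-dione
Conditions: 20 (2.1 equiv), Et3N (2.2 equiv), CH2Cl2, 0 °C; 19 added dropwise, 0 °C → rt; recrystallise
Reagents that add atoms: the second molecule of 1,3-thiazolidine-2-thione (20), S=C1NCCS1
Why: Double N-acylation (Schotten–Baumann-type acyl substitution, one thiazolidinethione per C(O)Cl, 2 HCl taken up by Et3N) gives the symmetrical, doubly activated succinate donor; adding the diacid chloride to excess nucleophile avoids mono-acylated material (no stereocentre).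

**Step 13**
Reactants: 18 and 21 (2 equiv used; one molecule incorporated)
Product: 22, O-TMS syn-aldol adduct: 18 extended at C12 to CH(OTMS)–CH[C(=O)Tzt]–CH2–C(=O)Tzt (Tzt = 2-thioxothiazolidin-3-yl), 12S,13R
Conditions: [Ni((S,S)-t-Bu-box)](OTf)2 (10 mol %), TMSOTf (1.3 equiv), 2,6-lutidine (3.3 equiv), PhMe/CH2Cl2 4:1, −78 → −20 °C
Reagents that add atoms: trimethylsilyl triflate, C[Si](C)(C)OS(=O)(=O)C(F)(F)F
Why: Catalytic enantioselective syn-aldol by soft enolisation of an N-acylthiazolidinethione on a chiral Ni(II)–bis(oxazoline) complex; the Z-enolate gives the syn relationship and the catalyst selects the aldehyde face to give 12S,13R, while lutidine-buffered TMSOTf only silylates the aldolate and leaves the ketone and alkene alone.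

**Step 14**
Reactants: 22
Product: 23, haterumaimide B
Conditions: NH3 (0.5 M in dioxane, 1.5 equiv), THF, −20 → 0 °C; then 1 M citric acid/MeOH, 0 °C
Reagents that add atoms: ammonia, N
Why: Aminolysis of one acyl-thiazolidinethione gives a primary amide that closes onto the second activated acyl group (aspartimide-type 5-exo-trig N-acylation) to form the succinimide under conditions too mild to epimerise C13 or conjugate the β,γ-enone, and dilute acid removes the TMS ether.

## Compound list

1 | methyl 3,3-dimethylpent-4-enoate | C=CC(C)(C)CC(=O)OC | starting material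
2 | methyl 3,3-dimethyl-5-oxopentanoate | O=CCC(C)(C)CC(=O)OC | intermediate
3 | methyl (4R)-4-chloro-3,3-dimethyl-5-oxopentanoate | O=C[C@H](Cl)C(C)(C)CC(=O)OC | intermediate
4 | tert-butyl 3-methylbut-2-enoate | CC(C)=CC(=O)OC(C)(C)C | starting material
5 | tert-butyl{[(1Z)-1-tert-butoxy-3-methylbuta-1,3-dien-1-yl]oxy}dimethylsilane | C=C(C)/C=C(/OC(C)(C)C)O[Si](C)(C)C(C)(C)C | intermediate
6 | 1-tert-butyl 9-methyl (2E,5S,6R)-6-chloro-5-hydroxy-3,7,7-trimethylnon-2-enedioate | CC(C)(C)OC(=O)/C=C(\C)C[C@H](O)[C@H](Cl)C(C)(C)CC(=O)OC | intermediate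
7 | 1-tert-butyl 9-methyl (2E,5R,6R)-5,6-dichloro-3,7,7-trimethylnon-2-enedioate | CC(C)(C)OC(=O)/C=C(\C)C[C@@H](Cl)[C@H](Cl)C(C)(C)CC(=O)OC | intermediate
8 | propargyl bromide (3-bromoprop-1-yne) | C#CCBr | starting material
9 | tert-butyl (2E,5R,6R)-5,6-dichloro-9-[methoxy(methyl)amino]-3,7,7-trimethyl-9-oxonon-2-enoate | CC(C)(C)OC(=O)/C=C(\C)C[C@@H](Cl)[C@H](Cl)C(C)(C)CC(=O)N(C)OC | intermediate (not isolated)
10 | tert-butyl (2E,5R,6R)-5,6-dichloro-3,7,7-trimethyl-9-oxododeca-2,10,11-trienoate | CC(C)(C)OC(=O)/C=C(\C)C[C@@H](Cl)[C@H](Cl)C(C)(C)CC(=O)C=C=C | intermediate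
11 | tert-butyl (2E,5R,6R,8Z)-5,6-dichloro-3,7,7-trimethyl-9-[(triethylsilyl)oxy]dodeca-2,8,10,11-tetraenoate | CC(C)(C)OC(=O)/C=C(\C)C[C@@H](Cl)[C@H](Cl)C(C)(C)/C=C(\O[Si](CC)(CC)CC)C=C=C | intermediate
12 | (2E,5R,6R,8Z)-5,6-dichloro-3,7,7-trimethyl-9-[(triethylsilyl)oxy]dodeca-2,8,10,11-tetraen-1-ol | OC/C=C(\C)C[C@@H](Cl)[C@H](Cl)C(C)(C)/C=C(\O[Si](CC)(CC)CC)C=C=C | intermediate
13 | (2E,5R,6R,8Z)-5,6-dichloro-3,7,7-trimethyl-9-[(triethylsilyl)oxy]dodeca-2,8,10,11-tetraenal | O=C/C=C(\C)C[C@@H](Cl)[C@H](Cl)C(C)(C)/C=C(\O[Si](CC)(CC)CC)C=C=C | intermediate (not isolated)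
14 | trans-decalin aldehyde: 2α,3β-Cl2, 4,4-Me2, 5α-H, 6-OTES/Δ6, 8=CH2, 9β-CHO, 10β-Me | C=C1C=C(O[Si](CC)(CC)CC)[C@H]2C(C)(C)[C@@H](Cl)[C@H](Cl)C[C@]2(C)[C@H]1C=O | intermediate
15 | keto aldehyde: 2α,3β-Cl2, 4,4-Me2, 5α-H, 6-oxo, 8=CH2, 9β-CHO, 10β-Me | C=C1CC(=O)[C@H]2C(C)(C)[C@@H](Cl)[C@H](Cl)C[C@]2(C)[C@H]1C=O | intermediate
16 | 2-(dichloromethyl)-4,4,5,5-tetramethyl-1,3,2-dioxaborolane | ClC(Cl)B1OC(C)(C)C(C)(C)O1 | starting material
17 | as 15 but 9β-[(E)-2-(pinacolboryl)ethenyl] in place of CHO | C=C1CC(=O)[C@H]2C(C)(C)[C@@H](Cl)[C@H](Cl)C[C@]2(C)[C@H]1/C=C/B1OC(C)(C)C(C)(C)O1 | intermediate (not isolated)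
18 | as 15 but 9β-CH2CHO (C12 aldehyde) | C=C1CC(=O)[C@H]2C(C)(C)[C@@H](Cl)[C@H](Cl)C[C@]2(C)[C@H]1CC=O | intermediate
19 | succinyl chloride | O=C(Cl)CCC(=O)Cl | starting material
20 | 1,3-thiazolidine-2-thione | S=C1NCCS1 | starting material
21 | 1,4-bis(2-thioxo-1,3-thiazolidin-3-yl)butane-1,4-dione | O=C(CCC(=O)N1CCSC1=S)N1CCSC1=S | intermediate
22 | (12S,13R) O-TMS syn-aldol adduct of 18 and 21 | C=C1CC(=O)[C@H]2C(C)(C)[C@@H](Cl)[C@H](Cl)C[C@]2(C)[C@H]1C[C@H](O[Si](C)(C)C)[C@@H](CC(=O)N3CCSC3=S)C(=O)N4CCSC4=S | intermediate
23 | haterumaimide B | C=C1CC(=O)[C@H]2C(C)(C)[C@@H](Cl)[C@H](Cl)C[C@]2(C)[C@H]1C[C@H](O)[C@H]1CC(=O)NC1=O | target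

## Step count and risks

Total steps: 14. Longest linear sequence: 12 (steps 1, 2, 4–11, 13, 14); steps 3 and 12 are single-step side branches.

Three steps most likely to fail:

1. **Step 9 (proposed new IMDA).** Risks are cis/trans-fusion mixtures and sluggish formation of the C5–C10 bond next to two quaternary centres. Fallback with known chemistry: use (E)-1-propenylmagnesium bromide in step 6 to make the crotonyl ketone. Its ordinary 2-silyloxydiene undergoes the established siloxydiene IMDA to the 8-methyl Δ6 silyl enol ether. Saegusa–Ito oxidation to the Δ7-en-6-one and deconjugative γ-deprotonation/kinetic α-protonation (with the C11 aldehyde temporarily reduced and protected) then move the alkene to the exocyclic 8(17) position.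

2. **Step 7 (regio- and Z-selective silyl dienol ether of the allenyl ketone).** Risks are γ-deprotonation to the conjugated enyne enol ether, the wrong enol ether geometry, and cyclopropane formation. Fallback: acylate Weinreb amide 9 with the lithium acetylide of a protected propargyl alcohol to give a conjugated ynone whose only enolisable position is C5. Form the α′-silyl enol ether by soft enolisation, then generate the terminal allene by Pd(0)/formate SN2′ hydride reduction of the propargylic carbonate (Tsuji allene synthesis).

3. **Step 5 (Appel inversion at the hindered C2 carbinol).** Risks are elimination to the conjugated dienoate, partial retention through chloronium participation, and δ-lactonisation of 6 before activation. Fallback: avoid alcohol activation and install both chlorides at once by a known catalytic enantioselective anti-dichlorination of the Z-allylic alcohol HOCH2–CH=CH–CMe2–CH2CO2Me (Ti/Schiff-base type; the alcohol comes from ozonolysis of 1, Z-olefination and reduction). Then join C1 to the E-alkenyl unit by sp3–sp2 coupling of the derived primary triflate with an alkenylcuprate.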